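**Retrosynthetic overview**
1. Target 25 ⇐ protected biflavone 23 (debenzylation, then demethylation of the 5-OMe next to the carbonyl) ⇐ chalcone 21 (iodine/DMSO oxidative cyclization) ⇐ Claisen–Schmidt aldol condensation of acetophenone 18 with 4-(benzyloxy)benzaldehyde 19. Ring C of flavone unit 2 is closed last, through the only free hydroxyl, which fixes the 3,6''-linkage.
2. 18 ⇐ ortho C-acetylation of phenol 16, whose free OH lies para to the inter-flavone bond (two equivalent ortho sites).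
3. Flavone unit 1 (15, ring C formed first) ⇐ 1,3-diketone 13 ⇐ key intermolecular aldol addition of the lithium enolate of α-aryl ketone 8 to ring A aldehyde 10 (forms C3–C4), then oxidation and acid cyclodehydration.
4. Ketone 8 ⇐ 2,4,6-trihydroxybenzaldehyde 1 (para-selective allylation, dibenzylation, one-carbon homologation, aryl Grignard addition, oxidation); 10 ⇐ 2-hydroxy-4,6-dimethoxybenzaldehyde 9.

Assumption: the target SMILES has no stereocentre and no specified configuration at the 3–6'' biaryl axis, so no stereocontrol is needed; the stereocentres in intermediates 7, 12, 13, 20 and 22 are racemic and are all destroyed later.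

**Step 1**
Reactants: 1 2,4,6-trihydroxybenzaldehyde
Product: 2 2,6-dihydroxy-4-(prop-2-en-1-yloxy)benzaldehyde
Conditions: allyl alcohol (1.0 equiv), PPh3, DIAD, THF, 0 °C → rt
Reagents that add atoms: allyl alcohol, C=CCO
Why: Mitsunobu etherification engages only the most acidic, non-chelated para hydroxyl and alkylates on oxygen, so the two hydrogen-bonded ortho hydroxyls stay free and the ring is not C-allylated.

**Step 2**
Reactants: 2 2,6-dihydroxy-4-(prop-2-en-1-yloxy)benzaldehyde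
Product: 3 2,6-bis(benzyloxy)-4-(prop-2-en-1-yloxy)benzaldehyde
Conditions: BnBr (2.5 equiv), K2CO3, DMF, 60 °C
Reagents that add atoms: benzyl bromide, BrCc1ccccc1
Why: Williamson etherification under forcing carbonate/DMF conditions caps both chelated ortho phenols as benzyl ethers, which last until step 15.

**Step 3**
Reactants: 3 2,6-bis(benzyloxy)-4-(prop-2-en-1-yloxy)benzaldehyde
Product: 4 1,3-bis(benzyloxy)-2-(2-methoxyethenyl)-5-(prop-2-en-1-yloxy)benzene (E/Z mixture)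
Conditions: Ph3P(CH2OMe)Cl, KOtBu, THF, 0 °C → rt
Reagents that add atoms: (methoxymethyl)triphenylphosphonium chloride, COC[P+](c1ccccc1)(c1ccccc1)c1ccccc1.[Cl-]
Why: Wittig methoxymethylenation of the non-enolisable aldehyde gives the one-carbon-homologated enol ether; its geometry is irrelevant because the alkene is hydrolysed next.

**Step 4**
Reactants: 4 1,3-bis(benzyloxy)-2-(2-methoxyethenyl)-5-(prop-2-en-1-yloxy)benzene
Product: 5 2-[2,6-bis(benzyloxy)-4-(prop-2-en-1-yloxy)phenyl]acetaldehyde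
Conditions: 2 M aq. HCl (cat.), THF, 45 °C; used crude
Reagents that add atoms: water, O
Why: Acid-catalysed enol ether hydrolysis (C-protonation, hydration of the oxocarbenium ion, loss of methanol) gives the arylacetaldehyde, and benzyl and allyl ethers are stable to dilute acid.

**Step 5**
Reactants: 5 2-[2,6-bis(benzyloxy)-4-(prop-2-en-1-yloxy)phenyl]acetaldehyde; 6 (4-methoxyphenyl)magnesium bromide
Product: 7 2-[2,6-bis(benzyloxy)-4-(prop-2-en-1-yloxy)phenyl]-1-(4-methoxyphenyl)ethan-1-ol (racemic)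
Conditions: THF, −78 → −20 °C; then sat. aq. NH4Cl
Reagents that add atoms: none
Why: Grignard 1,2-addition at low temperature outruns enolisation of the aldehyde and installs ring B of flavone unit 1; the racemic carbinol centre is removed in step 6.

**Step 6**
Reactants: 7 2-[2,6-bis(benzyloxy)-4-(prop-2-en-1-yloxy)phenyl]-1-(4-methoxyphenyl)ethan-1-ol
Product: 8 2-[2,6-bis(benzyloxy)-4-(prop-2-en-1-yloxy)phenyl]-1-(4-methoxyphenyl)ethan-1-one
Conditions: Dess–Martin periodinane, pyridine, CH2Cl2, 0 °C → rt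
Reagents that add atoms: none
Why: Buffered Dess–Martin oxidation converts the benzylic secondary alcohol into the α-aryl ketone without touching the allyl or benzyl ethers.

**Step 7**
Reactants: 9 2-hydroxy-4,6-dimethoxybenzaldehyde
Product: 10 2,4-dimethoxy-6-(methoxymethoxy)benzaldehyde
Conditions: MOMCl, K2CO3, acetone, reflux
Reagents that add atoms: chloromethyl methyl ether, COCCl
Why: O-alkylation of the chelated phenol gives an acetal-type ether that survives the basic aldol and is later removed by acid without affecting benzyl or allyl ethers.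

**Step 8**
Reactants: 8 2-[2,6-bis(benzyloxy)-4-(prop-2-en-1-yloxy)phenyl]-1-(4-methoxyphenyl)ethan-1-one; 10 2,4-dimethoxy-6-(methoxymethoxy)benzaldehyde
Product: 12 2-[2,6-bis(benzyloxy)-4-(prop-2-en-1-yloxy)phenyl]-3-[2,4-dimethoxy-6-(methoxymethoxy)phenyl]-3-hydroxy-1-(4-methoxyphenyl)propan-1-one (racemic diastereomer mixture), via lithium enolate 11 (not isolated)
Conditions: LiN(SiMe3)2 (1.1 equiv), THF, −78 °C; then 10, −78 °C; AcOH quench at −78 °C
Reagents that add atoms: none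
Why: Directed crossed aldol addition of the preformed enolate of 8 (one enolisable site) to the non-enolisable aldehyde 10 forms the C3–C4 bond of flavone unit 1; the cold quench prevents retro-aldol, and the two unselectively formed stereocentres are erased in steps 9 and 10.

**Step 9**
Reactants: 12 the aldol adduct
Product: 13 2-[2,6-bis(benzyloxy)-4-(prop-2-en-1-yloxy)phenyl]-1-[2,4-dimethoxy-6-(methoxymethoxy)phenyl]-3-(4-methoxyphenyl)propane-1,3-dione
Conditions: Dess–Martin periodinane, pyridine, CH2Cl2, rt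
Reagents that add atoms: none
Why: Dess–Martin oxidation of the β-hydroxy ketone under non-basic, buffered conditions gives the 2-aryl-1,3-diketone without retro-aldol cleavage or ionisation of the electron-rich benzylic alcohol.

**Step 10**
Reactants: 13 the MOM-protected 1,3-diketone
Product: 15 3-[2,6-bis(benzyloxy)-4-(prop-2-en-1-yloxy)phenyl]-5,7-dimethoxy-2-(4-methoxyphenyl)-4H-chromen-4-one, via hydroxy diketone 14 (not isolated)
Conditions: HCl (3 M in MeOH, cat.), THF, 50 °C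
Reagents that add atoms: none
Why: Acidic MOM cleavage frees the ortho phenol, which adds to the distal (4-methoxybenzoyl) carbonyl and dehydrates (the cyclodehydration of the Baker–Venkataraman flavone synthesis) to close ring C of flavone unit 1.

**Step 11**
Reactants: 15 the allyl-protected flavone
Product: 16 3-[2,6-bis(benzyloxy)-4-hydroxyphenyl]-5,7-dimethoxy-2-(4-methoxyphenyl)-4H-chromen-4-one
Conditions: Pd(PPh3)4 (5 mol %), morpholine, THF, rt
Reagents that add atoms: none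
Why: Tsuji–Trost deallylation by zerovalent palladium, with morpholine as allyl acceptor, removes only the allyl ether and frees the phenol para to the inter-flavone bond.

**Step 12**
Reactants: 16 the phenol
Product: 18 3-[3-acetyl-2,6-bis(benzyloxy)-4-hydroxyphenyl]-5,7-dimethoxy-2-(4-methoxyphenyl)-4H-chromen-4-one, via aryl acetate 17 (not isolated)
Conditions: Ac2O (1.5 equiv), BF3·OEt2, ClCH2CH2Cl, 0 → 50 °C; then MeOH–H2O, 60 °C
Reagents that add atoms: acetic anhydride, CC(=O)OC(C)=O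
Why: O-acetylation then BF3-promoted Fries rearrangement places the acetyl ortho to the phenol on the phloroglucinol-type ring; the para position is blocked and the two ortho positions are equivalent, while ring A of the chromone is deactivated by its BF3-complexed carbonyl.

**Step 13**
Reactants: 18 the acetophenone; 19 4-(benzyloxy)benzaldehyde
Product: 21 3-{2,6-bis(benzyloxy)-3-[(2E)-3-(4-benzyloxyphenyl)prop-2-enoyl]-4-hydroxyphenyl}-5,7-dimethoxy-2-(4-methoxyphenyl)-4H-chromen-4-one, via aldol adduct 20 (not isolated)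
Conditions: KOH (50 % aq.), EtOH–THF, rt, 36 h; then AcOH
Reagents that add atoms: none
Why: Claisen–Schmidt aldol condensation of the methyl ketone with a non-enolisable aldehyde gives the E-chalcone by E1cB dehydration; any hydroxide-opened chromone of unit 1 recloses on acidification.

**Step 14**
Reactants: 21 the chalcone
Product: 23 5,7-bis(benzyloxy)-2-[4-(benzyloxy)phenyl]-6-[5,7-dimethoxy-2-(4-methoxyphenyl)-4-oxo-4H-chromen-3-yl]-4H-chromen-4-one, via flavanone 22 (not isolated)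
Conditions: I2 (10 mol %), DMSO, 120 °C
Reagents that add atoms: none
Why: Iodine/DMSO oxidative cyclization closes ring C of flavone unit 2 by oxa-Michael addition of the only free ortho hydroxyl (the one para to the inter-flavone bond), which fixes the 6''-linkage, and then dehydrogenates the flavanone, removing its stereocentre.

**Step 15**
Reactants: 23 the tribenzyl biflavone
Product: 24 5,7-dihydroxy-2-(4-hydroxyphenyl)-6-[5,7-dimethoxy-2-(4-methoxyphenyl)-4-oxo-4H-chromen-3-yl]-4H-chromen-4-one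
Conditions: H2 (1 atm), 10 % Pd/C, THF–MeOH, rt
Reagents that add atoms: none
Why: Catalytic hydrogenolysis cleaves the three aryl benzyl ethers under neutral conditions that leave the methyl ethers and both chromone C2=C3 bonds intact.

**Step 16**
Reactants: 24 the 5-O-methyl biflavone
Product: 25 5,7-dihydroxy-6-[5-hydroxy-7-methoxy-2-(4-methoxyphenyl)-4-oxo-4H-chromen-3-yl]-2-(4-hydroxyphenyl)-4H-chromen-4-one (target)
Conditions: BCl3 (1 M in CH2Cl2, excess), CH2Cl2, −40 °C → rt; then H2O–MeOH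
Reagents that add atoms: none
Why: Chelation-directed Lewis-acid demethylation: BCl3 bound to the C4 carbonyl cleaves only the adjacent 5-OMe of unit 1, leaving the 7-OMe and 4'-OMe groups.

**Compound list**
1 | 2,4,6-trihydroxybenzaldehyde | O=Cc1c(O)cc(O)cc1O | starting material
2 | 2,6-dihydroxy-4-(prop-2-en-1-yloxy)benzaldehyde | O=Cc1c(O)cc(OCC=C)cc1O | intermediate
3 | 2,6-bis(benzyloxy)-4-(prop-2-en-1-yloxy)benzaldehyde | O=Cc1c(OCc2ccccc2)cc(OCC=C)cc1OCc1ccccc1 | intermediate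
4 | 1,3-bis(benzyloxy)-2-(2-methoxyethenyl)-5-(prop-2-en-1-yloxy)benzene, E/Z mixture | COC=Cc1c(OCc2ccccc2)cc(OCC=C)cc1OCc1ccccc1 | intermediate
5 | 2-[2,6-bis(benzyloxy)-4-(prop-2-en-1-yloxy)phenyl]acetaldehyde | O=CCc1c(OCc2ccccc2)cc(OCC=C)cc1OCc1ccccc1 | intermediate
6 | (4-methoxyphenyl)magnesium bromide | COc1ccc([Mg]Br)cc1 | starting material
7 | 2-[2,6-bis(benzyloxy)-4-(prop-2-en-1-yloxy)phenyl]-1-(4-methoxyphenyl)ethan-1-ol, racemic | COc1ccc(C(O)Cc2c(OCc3ccccc3)cc(OCC=C)cc2OCc2ccccc2)cc1 | intermediate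
8 | 2-[2,6-bis(benzyloxy)-4-(prop-2-en-1-yloxy)phenyl]-1-(4-methoxyphenyl)ethan-1-one | COc1ccc(C(=O)Cc2c(OCc3ccccc3)cc(OCC=C)cc2OCc2ccccc2)cc1 | intermediate
9 | 2-hydroxy-4,6-dimethoxybenzaldehyde | COc1cc(O)c(C=O)c(OC)c1 | starting material
10 | 2,4-dimethoxy-6-(methoxymethoxy)benzaldehyde | COCOc1cc(OC)cc(OC)c1C=O | intermediate
11 | lithium enolate of 8 (lithium 2-aryl-1-(4-methoxyphenyl)ethen-1-olate), not isolated | COc1ccc(C([O-])=Cc2c(OCc3ccccc3)cc(OCC=C)cc2OCc2ccccc2)cc1.[Li+] | intermediate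
12 | 2-[2,6-bis(benzyloxy)-4-(prop-2-en-1-yloxy)phenyl]-3-[2,4-dimethoxy-6-(methoxymethoxy)phenyl]-3-hydroxy-1-(4-methoxyphenyl)propan-1-one, racemic diastereomer mixture | COc1ccc(C(=O)C(c2c(OCc3ccccc3)cc(OCC=C)cc2OCc2ccccc2)C(O)c2c(OCOC)cc(OC)cc2OC)cc1 | intermediate
13 | 2-[2,6-bis(benzyloxy)-4-(prop-2-en-1-yloxy)phenyl]-1-[2,4-dimethoxy-6-(methoxymethoxy)phenyl]-3-(4-methoxyphenyl)propane-1,3-dione, racemic/enolisable | COc1ccc(C(=O)C(c2c(OCc3ccccc3)cc(OCC=C)cc2OCc2ccccc2)C(=O)c2c(OCOC)cc(OC)cc2OC)cc1 | intermediate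
14 | 2-[2,6-bis(benzyloxy)-4-(prop-2-en-1-yloxy)phenyl]-1-(2-hydroxy-4,6-dimethoxyphenyl)-3-(4-methoxyphenyl)propane-1,3-dione, not isolated | COc1ccc(C(=O)C(c2c(OCc3ccccc3)cc(OCC=C)cc2OCc2ccccc2)C(=O)c2c(O)cc(OC)cc2OC)cc1 | intermediate
15 | 3-[2,6-bis(benzyloxy)-4-(prop-2-en-1-yloxy)phenyl]-5,7-dimethoxy-2-(4-methoxyphenyl)-4H-chromen-4-one | COc1ccc(-c2oc3cc(OC)cc(OC)c3c(=O)c2-c2c(OCc3ccccc3)cc(OCC=C)cc2OCc2ccccc2)cc1 | intermediate
16 | 3-[2,6-bis(benzyloxy)-4-hydroxyphenyl]-5,7-dimethoxy-2-(4-methoxyphenyl)-4H-chromen-4-one | COc1ccc(-c2oc3cc(OC)cc(OC)c3c(=O)c2-c2c(OCc3ccccc3)cc(O)cc2OCc2ccccc2)cc1 | intermediate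
17 | 3,5-bis(benzyloxy)-4-[5,7-dimethoxy-2-(4-methoxyphenyl)-4-oxo-4H-chromen-3-yl]phenyl acetate, not isolated | COc1ccc(-c2oc3cc(OC)cc(OC)c3c(=O)c2-c2c(OCc3ccccc3)cc(OC(C)=O)cc2OCc2ccccc2)cc1 | intermediate
18 | 3-[3-acetyl-2,6-bis(benzyloxy)-4-hydroxyphenyl]-5,7-dimethoxy-2-(4-methoxyphenyl)-4H-chromen-4-one | COc1ccc(-c2oc3cc(OC)cc(OC)c3c(=O)c2-c2c(OCc3ccccc3)cc(O)c(C(C)=O)c2OCc2ccccc2)cc1 | intermediate
19 | 4-(benzyloxy)benzaldehyde | O=Cc1ccc(OCc2ccccc2)cc1 | starting material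
20 | 3-{2,6-bis(benzyloxy)-3-[3-(4-benzyloxyphenyl)-3-hydroxypropanoyl]-4-hydroxyphenyl}-5,7-dimethoxy-2-(4-methoxyphenyl)-4H-chromen-4-one, racemic, not isolated | COc1ccc(-c2oc3cc(OC)cc(OC)c3c(=O)c2-c2c(OCc3ccccc3)cc(O)c(C(=O)CC(O)c3ccc(OCc4ccccc4)cc3)c2OCc2ccccc2)cc1 | intermediate
21 | 3-{2,6-bis(benzyloxy)-3-[(2E)-3-(4-benzyloxyphenyl)prop-2-enoyl]-4-hydroxyphenyl}-5,7-dimethoxy-2-(4-methoxyphenyl)-4H-chromen-4-one | COc1ccc(-c2oc3cc(OC)cc(OC)c3c(=O)c2-c2c(OCc3ccccc3)cc(O)c(C(=O)/C=C/c3ccc(OCc4ccccc4)cc3)c2OCc2ccccc2)cc1 | intermediate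
22 | 5,7-bis(benzyloxy)-2-[4-(benzyloxy)phenyl]-6-[5,7-dimethoxy-2-(4-methoxyphenyl)-4-oxo-4H-chromen-3-yl]-2,3-dihydro-4H-chromen-4-one, racemic, not isolated | COc1ccc(-c2oc3cc(OC)cc(OC)c3c(=O)c2-c2c(OCc3ccccc3)cc3OC(c4ccc(OCc5ccccc5)cc4)CC(=O)c3c2OCc2ccccc2)cc1 | intermediate
23 | 5,7-bis(benzyloxy)-2-[4-(benzyloxy)phenyl]-6-[5,7-dimethoxy-2-(4-methoxyphenyl)-4-oxo-4H-chromen-3-yl]-4H-chromen-4-one | COc1ccc(-c2oc3cc(OC)cc(OC)c3c(=O)c2-c2c(OCc3ccccc3)cc3oc(-c4ccc(OCc5ccccc5)cc4)cc(=O)c3c2OCc2ccccc2)cc1 | intermediate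
24 | 5,7-dihydroxy-2-(4-hydroxyphenyl)-6-[5,7-dimethoxy-2-(4-methoxyphenyl)-4-oxo-4H-chromen-3-yl]-4H-chromen-4-one | COc1ccc(-c2oc3cc(OC)cc(OC)c3c(=O)c2-c2c(O)cc3oc(-c4ccc(O)cc4)cc(=O)c3c2O)cc1 | intermediate
25 | 5,7-dihydroxy-6-[5-hydroxy-7-methoxy-2-(4-methoxyphenyl)-4-oxo-4H-chromen-3-yl]-2-(4-hydroxyphenyl)-4H-chromen-4-one | COc1ccc(-c2oc3cc(OC)cc(O)c3c(=O)c2-c2c(O)cc3oc(-c4ccc(O)cc4)cc(=O)c3c2O)cc1 | target

**Step count and risks**
Total: 16 steps. Longest linear sequence: 15 steps (1 → 25 through steps 1–6 and 8–16; step 7 is a one-step branch).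

Most likely to fail:

Step 8 (congested aldol between a hindered α-aryl ketone enolate and an electron-rich, di-ortho-substituted aldehyde; low conversion or retro-aldol). The fallback sets out from ketone 8 and replaces the aldol/oxidation pair by an intermolecular Claisen condensation. Commercial 2,4,6-trihydroxybenzoic acid is converted with acetone, (CF3CO)2O and CF3CO2H into 5,7-dihydroxy-2,2-dimethyl-4H-1,3-benzodioxin-4-one F1. Methylation (MeI, K2CO3, DMF, 50 °C) gives 5,7-dimethoxy-2,2-dimethyl-4H-1,3-benzodioxin-4-one F2. The lithium enolate of 8 (LiN(SiMe3)2, 2.2 equiv, THF, −78 → 0 °C) attacks the activated ester carbonyl of F2; the ring opens with loss of acetone and delivers hydroxy diketone 14 directly. The route is rejoined at 14, which cyclodehydrates to 15 under the acid conditions of step 10.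

Step 12 (late Friedel–Crafts/Fries acetylation in the presence of benzyl ethers and a Lewis-basic chromone). The fallback sets out from phenol 16 and builds the acetyl group in three mild operations. Ortho-formylation (MgCl2, Et3N, paraformaldehyde, MeCN, reflux) gives 3-[2,6-bis(benzyloxy)-3-formyl-4-hydroxyphenyl]-5,7-dimethoxy-2-(4-methoxyphenyl)-4H-chromen-4-one F3. Addition of MeMgBr (THF, −78 °C) gives racemic 3-[2,6-bis(benzyloxy)-4-hydroxy-3-(1-hydroxyethyl)phenyl]-5,7-dimethoxy-2-(4-methoxyphenyl)-4H-chromen-4-one F4. Oxidation with MnO2 (CH2Cl2, rt) returns the route at acetophenone 18.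

Step 13 (aqueous hydroxide with a base-sensitive 2,3-diarylchromone and a hindered, chelated acetophenone; this also removes the iodine step 14). The fallback sets out from acetophenone 18 and closes ring C of flavone unit 2 by a Baker–Venkataraman sequence. Acylation with 4-(benzyloxy)benzoyl chloride (pyridine, DMAP, CH2Cl2) gives 3-acetyl-2,4-bis(benzyloxy)-? positional name: 2-acetyl-3,5-bis(benzyloxy)-4-[5,7-dimethoxy-2-(4-methoxyphenyl)-4-oxo-4H-chromen-3-yl]phenyl 4-(benzyloxy)benzoate F5. Intramolecular acyl transfer with the non-nucleophilic base LiN(SiMe3)2 (THF, −78 → 0 °C) gives 1-{2,4-bis(benzyloxy)-3-[5,7-dimethoxy-2-(4-methoxyphenyl)-4-oxo-4H-chromen-3-yl]-6-hydroxyphenyl}-3-[4-(benzyloxy)phenyl]propane-1,3-dione F6. Cyclodehydration (p-TsOH·H2O cat., toluene, 80 °C) through the same single free hydroxyl rejoins the route at protected biflavone 23.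

**Further compounds**
F1 | step 8 | 5,7-dihydroxy-2,2-dimethyl-4H-1,3-benzodioxin-4-one | CC1(C)OC(=O)c2c(O)cc(O)cc2O1
F2 | step 8 | 5,7-dimethoxy-2,2-dimethyl-4H-1,3-benzodioxin-4-one | CC1(C)OC(=O)c2c(OC)cc(OC)cc2O1
F3 | step 12 | 3-[2,6-bis(benzyloxy)-3-formyl-4-hydroxyphenyl]-5,7-dimethoxy-2-(4-methoxyphenyl)-4H-chromen-4-one | COc1ccc(-c2oc3cc(OC)cc(OC)c3c(=O)c2-c2c(OCc3ccccc3)cc(O)c(C=O)c2OCc2ccccc2)cc1
F4 | step 12 | 3-[2,6-bis(benzyloxy)-4-hydroxy-3-(1-hydroxyethyl)phenyl]-5,7-dimethoxy-2-(4-methoxyphenyl)-4H-chromen-4-one, racemic | COc1ccc(-c2oc3cc(OC)cc(OC)c3c(=O)c2-c2c(OCc3ccccc3)cc(O)c(C(C)O)c2OCc2ccccc2)cc1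
F5 | step 13 | 2-acetyl-3,5-bis(benzyloxy)-4-[5,7-dimethoxy-2-(4-methoxyphenyl)-4-oxo-4H-chromen-3-yl]phenyl 4-(benzyloxy)benzoate | COc1ccc(-c2oc3cc(OC)cc(OC)c3c(=O)c2-c2c(OCc3ccccc3)cc(OC(=O)c3ccc(OCc4ccccc4)cc3)c(C(C)=O)c2OCc2ccccc2)cc1
F6 | step 13 | 1-{2,4-bis(benzyloxy)-3-[5,7-dimethoxy-2-(4-methoxyphenyl)-4-oxo-4H-chromen-3-yl]-6-hydroxyphenyl}-3-[4-(benzyloxy)phenyl]propane-1,3-dione | COc1ccc(-c2oc3cc(OC)cc(OC)c3c(=O)c2-c2c(OCc3ccccc3)cc(O)c(C(=O)CC(=O)c3ccc(OCc4ccccc4)cc3)c2OCc2ccccc2)cc1
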